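The constants used here are assumed; the result is computed.

Which form holds most of the L after 25 min in each flask, and how much of the L charged does it hold?

| flask | L | X | time |
|---|---|---|---|
| cedar | 0.060 M | 0.800 equiv | 25 min |
| larch | 0.060 M | 1.20 equiv | 25 min |
| alder | 0.060 M | 1.80 equiv | 25 min |

    L + X ⇌ L.X (K1 = 6.7 M⁻¹, k1 = 0.62 M⁻¹ s⁻¹)
    L.X ⇌ D + Z (K2 = 0.0032 M, k2 = 0.0032 s⁻¹)

- which of these there is most of at the end, counted by the L in it, cedar (L / L.X / D)
- which of these there is most of at the end, counted by the L in it, larch (L / L.X / D)
- which of these there is most of at the end, counted by the L in it, alder (L / L.X / D)
- how much there is at the end of the one of these that leads, in percent of the L charged: cedar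
- how much there is at the end of the one of these that leads, in percent of the L charged: larch
- how much there is at the end of the one of these that leads, in percent of the L charged: alder

First I ask whether I may reckon by balance. In cedar the first step has a forward half-life for L of 0.39 min, and the second step has one for L.X of 3.6 min. The run is longer than that second half-life, and a way back can add to the rate of approach, so I take each flask to be at balance, which is thermodynamic control.

Then, who leads? At balance of the first step, L.X over L equals K1 times free X, so the two hold equal shares when free X stands at one over K1, 0.149 M. I call this the even level. The largest charge of X, in alder, is 0.108 M, below that level, and free X cannot exceed its charge, so L outweighs L.X in each flask. Each D comes with one Z, so D is the square root of K2 times L.X. With L.X under half the charge of L, D stays under 0.00980 M, while L stays above 0.0251 M. So L leads.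

How much L? I treat the second step as a correction. The first step by itself puts 0.0117 M into L.X in cedar, 0.0163 M in larch and 0.0219 M in alder. Draining D from L.X lowers L, but the first step gives part back: L falls by D divided by one plus K1 times (L charged plus X charged minus twice L.X). In alder that is 0.00458 M, less than the L.X it corrects. I commit to L at 73.9% in cedar, 65.6% in larch and 55.8% in alder.

The forecast names L, L and L for cedar, larch and alder, at 74.4%, 66.1% and 56.3%, holding that “every run has therefore reached full equilibrium”.

The flasks give L at 74.4% in cedar, L at 66.1% in larch and L at 56.3% in alder, so in alder my figure sits 0.51 percentage points low. In larch the first step had done half of its turnover by 0.101 min, and L already stood at 66.1% at 12.5 min, as it does at 25.0 min, 66.1%. In alder free X ends at 0.0818 M, which is 0.548 of the even level, and L.X over L reads 0.548. A flask like larch but with 4.80 equiv of X ends with 0.247 M free, above the even level, and there L.X leads with 51.9% against 31.4% of L.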